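Ring B is disconnected between B-C1 and B-C6. Its oxygens sit on B-C2 and B-C4, while B-C1 and B-C6 hold the carboxyl and heptyl carbons. This is the 1,3-alternation left when a linear poly-β-keto chain folds, so benzyl 3,5,7-trioxotetradecanoate, obtained by acylketene trapping from a diketo-dioxinone, is the direct precursor. One carbonate-then-acid operation forges the B-C1–B-C6 bond, closes ring B and aromatises it. The resulting resorcylate has a free B-C4 hydroxyl and a B-C2 hydroxyl tied up by the ester. Selective acylation with an O-benzyl ring A acid (from olivetol), methylation and one hydrogenolysis then finish the depside.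

Key step: step 4

Remark on the chemistry: ring B is numbered from the carboxyl carbon (B-C1) through the methoxy carbon (B-C2) and the depside oxygen carbon (B-C4) to the heptyl carbon (B-C6). The nucleophilic chain carbon C2 lies between the ester and the C3 ketone, so its enolate double bond C2=C3 is inside the ring being formed; the closure is therefore classed as 6-(enolendo)-exo-trig. The target has no stereocentre.

Step 1
Reactants: 1 2,2,6-trimethyl-4H-1,3-dioxin-4-one
Product: 3 2,2-dimethyl-6-(2-oxopropyl)-4H-1,3-dioxin-4-one, via lithium dienolate 2 (not isolated)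
Conditions: LiN(SiMe3)2, THF, −78 °C; AcCl (0.5 equiv), −78 → 0 °C; aq. NH4Cl
Reagents that add atoms: acetyl chloride CC(Cl)=O
Why: Crossed Claisen-type C-acylation of the vinylogous lithium enolate at its terminal (former 6-methyl) carbon, run with the dienolate in excess because the more acidic product consumes a second equivalent of it.

Step 2
Reactants: 3 2,2-dimethyl-6-(2-oxopropyl)-4H-1,3-dioxin-4-one; 4 octanoyl chloride
Product: 6 6-(2,4-dioxoundecyl)-2,2-dimethyl-4H-1,3-dioxin-4-one, via dilithium dianion 5 (not isolated)
Conditions: LiN(iPr)2 (2.1 equiv), THF, −78 °C; 4 (0.5 equiv), −78 → −40 °C; aq. NH4Cl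
Reagents that add atoms: none
Why: Claisen acylation of a 1,3-dicarbonyl-type dianion, which should react at its terminal, last-formed and most basic carbanion centre, the dianion being held in excess over the acid chloride to suppress double acylation.

Step 3
Reactants: 6 6-(2,4-dioxoundecyl)-2,2-dimethyl-4H-1,3-dioxin-4-one; 7 benzyl alcohol
Product: 9 benzyl 3,5,7-trioxotetradecanoate, via acylketene 8 (not isolated)
Conditions: 7 (1.1 equiv), toluene, 110 °C; concentrate, use crude
Reagents that add atoms: none
Why: Thermal retro-hetero-Diels–Alder fragmentation of the dioxinone expels acetone, and the acylketene should be captured by benzyl alcohol faster than by its own enol oxygen, giving the β-keto ester (acylketene trapping).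

Step 4
Reactants: 9 benzyl 3,5,7-trioxotetradecanoate
Product: 11 benzyl 2-heptyl-4,6-dihydroxybenzoate, via aldol adduct 10 (not isolated)
Conditions: Cs2CO3, iPrOH/CH2Cl2, rt; then HCl (4 M in dioxane), rt
Reagents that add atoms: none
Why: Cs2CO3 deprotonates the doubly activated chain C2 (between the benzyl ester and the C3 ketone) and this carbon adds to the C7 ketone in an intramolecular aldol addition that forms the chain C2–C7 bond (B-C1–B-C6) and gives cyclohexanedione 10; acid then eliminates the tertiary hydroxyl and the C3 and C5 carbonyls tautomerise to the phenols on B-C2 and B-C4, with aromatisation as the driving force. The closest known reaction type is the biomimetic aldol aromatisation of 3,5,7-triketo esters to 6-alkyl-β-resorcylates. Ring B closes by 6-exo-trig attack on the C7 carbonyl, classed as 6-(enolendo)-exo-trig through the C2=C3 ketone enolate (6-(enolexo) if the anion is drawn through the ester enolate), both favoured modes. No stereocentre is set, since the two sp3 centres of 10 are erased on aromatisation. The step needs chemoselectivity for the C2-to-C7 aldol over Claisen attack of C6 on the ester carbon, over O-cyclisation onto the ester to a pyranone and over aldol from the singly activated C8; the C7 ketone is a far better electrophile than the benzyl ester, C2 is far more acidic than C8, and a mild carbonate base at room temperature should not drive the alkoxide-expelling pathways. The hindered, weakly nucleophilic alcohol cosolvent should keep the benzyl ester from exchanging.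

Step 5
Reactants: 12 olivetol (5-pentylbenzene-1,3-diol)
Product: 14 2,4-dihydroxy-6-pentylbenzaldehyde, via iminium chloride 13 (not isolated)
Conditions: POCl3, DMF, 0 °C → rt; then H2O, 50 °C
Reagents that add atoms: N,N-dimethylformamide CN(C)C=O; water O
Why: Vilsmeier–Haack formylation, in which the chloroiminium ion should attack the ring position para to one hydroxyl and ortho to the other in preference to the more crowded carbon between the two hydroxyls, hydrolysis of the iminium salt then giving the aldehyde.

Step 6
Reactants: 14 2,4-dihydroxy-6-pentylbenzaldehyde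
Product: 15 2-hydroxy-4-methoxy-6-pentylbenzaldehyde
Conditions: MeI (1.05 equiv), K2CO3 (1 equiv), acetone, rt
Reagents that add atoms: iodomethane CI
Why: Williamson etherification in which one equivalent of MeI should methylate only the free, more acidic 4-hydroxyl, the 2-hydroxyl being held in a hydrogen bond to the formyl group.

Step 7
Reactants: 15 2-hydroxy-4-methoxy-6-pentylbenzaldehyde
Product: 16 2-(benzyloxy)-4-methoxy-6-pentylbenzaldehyde
Conditions: BnBr, K2CO3, DMF, 60 °C
Reagents that add atoms: benzyl bromide BrCc1ccccc1
Why: Williamson benzylation of the remaining chelated phenol under more forcing conditions, with no other nucleophilic site left in the molecule.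

Step 8
Reactants: 16 2-(benzyloxy)-4-methoxy-6-pentylbenzaldehyde
Product: 17 2-(benzyloxy)-4-methoxy-6-pentylbenzoic acid
Conditions: NaClO2, NaH2PO4, 2-methyl-2-butene, tBuOH/H2O, rt
Reagents that add atoms: sodium chlorite [Na+].[O-]Cl=O
Why: Pinnick oxidation converts the aldehyde into the acid without touching the benzyl or methyl ethers, 2-methyl-2-butene removing the HOCl that would otherwise chlorinate the electron-rich ring.

Step 9
Reactants: 17 2-(benzyloxy)-4-methoxy-6-pentylbenzoic acid; 11 benzyl 2-heptyl-4,6-dihydroxybenzoate
Product: 19 benzyl 4-{[2-(benzyloxy)-4-methoxy-6-pentylbenzoyl]oxy}-2-heptyl-6-hydroxybenzoate, via acid chloride 18 (not isolated)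
Conditions: (COCl)2, DMF (cat.), CH2Cl2, 0 °C → rt, evaporate; then 11, pyridine, 4-(dimethylamino)pyridine (cat.), CH2Cl2, 0 °C → rt
Reagents that add atoms: none
Why: Acid chloride formation followed by nucleophile-catalysed O-acylation (depside esterification), in which only the free B-C4 hydroxyl should react because the B-C2 hydroxyl is hydrogen-bonded to and flanked by the benzyl ester.

Step 10
Reactants: 19 benzyl 4-{[2-(benzyloxy)-4-methoxy-6-pentylbenzoyl]oxy}-2-heptyl-6-hydroxybenzoate
Product: 20 benzyl 4-{[2-(benzyloxy)-4-methoxy-6-pentylbenzoyl]oxy}-2-heptyl-6-methoxybenzoate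
Conditions: MeI, K2CO3, acetone (dry), 50 °C
Reagents that add atoms: iodomethane CI
Why: Williamson methylation of the single remaining phenol, the depside carbonyl being shielded by its two ortho substituents (benzyloxy and pentyl) so that it should resist attack by phenoxide or carbonate under anhydrous conditions.

Step 11
Reactants: 20 benzyl 4-{[2-(benzyloxy)-4-methoxy-6-pentylbenzoyl]oxy}-2-heptyl-6-methoxybenzoate
Product: 21 2-heptyl-4-[(2-hydroxy-4-methoxy-6-pentylbenzoyl)oxy]-6-methoxybenzoic acid
Conditions: H2 (1 atm), 10% Pd/C, EtOAc, rt
Reagents that add atoms: none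
Why: Catalytic hydrogenolysis should cleave the benzyl ester and the benzyl aryl ether in one operation, while the aryl ester link, the methyl ethers and both arenes are inert under these conditions.

Compound list
1 | 2,2,6-trimethyl-4H-1,3-dioxin-4-one | CC1=CC(=O)OC(C)(C)O1 | starting material
2 | lithium dienolate of 1 (lithium 2,2-dimethyl-6-methylidene-6H-1,3-dioxin-4-olate) | [Li+].C=C1C=C([O-])OC(C)(C)O1 | intermediate (not isolated)
3 | 2,2-dimethyl-6-(2-oxopropyl)-4H-1,3-dioxin-4-one | CC(=O)CC1=CC(=O)OC(C)(C)O1 | intermediate
4 | octanoyl chloride | CCCCCCCC(=O)Cl | starting material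
5 | dilithium dianion of 3 (deprotonated at the ring-bound CH2 and at the terminal CH3) | [Li+].[Li+].C=C([O-])C=C1C=C([O-])OC(C)(C)O1 | intermediate (not isolated)
6 | 6-(2,4-dioxoundecyl)-2,2-dimethyl-4H-1,3-dioxin-4-one | CCCCCCCC(=O)CC(=O)CC1=CC(=O)OC(C)(C)O1 | intermediate
7 | benzyl alcohol | OCc1ccccc1 | starting material
8 | 3,5,7-trioxotetradec-1-en-1-one (acylketene) | O=C=CC(=O)CC(=O)CC(=O)CCCCCCC | intermediate (not isolated)
9 | benzyl 3,5,7-trioxotetradecanoate | CCCCCCCC(=O)CC(=O)CC(=O)CC(=O)OCc1ccccc1 | intermediate
10 | benzyl 2-heptyl-2-hydroxy-4,6-dioxocyclohexane-1-carboxylate (aldol adduct, transient mixture of stereoisomers) | CCCCCCCC1(O)CC(=O)CC(=O)C1C(=O)OCc1ccccc1 | intermediate (not isolated)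
11 | benzyl 2-heptyl-4,6-dihydroxybenzoate | CCCCCCCc1cc(O)cc(O)c1C(=O)OCc1ccccc1 | intermediate
12 | olivetol (5-pentylbenzene-1,3-diol) | CCCCCc1cc(O)cc(O)c1 | starting material
13 | N-[(2,4-dihydroxy-6-pentylphenyl)methylidene]-N-methylmethanaminium chloride | CCCCCc1cc(O)cc(O)c1C=[N+](C)C.[Cl-] | intermediate (not isolated)
14 | 2,4-dihydroxy-6-pentylbenzaldehyde | CCCCCc1cc(O)cc(O)c1C=O | intermediate
15 | 2-hydroxy-4-methoxy-6-pentylbenzaldehyde | CCCCCc1cc(OC)cc(O)c1C=O | intermediate
16 | 2-(benzyloxy)-4-methoxy-6-pentylbenzaldehyde | CCCCCc1cc(OC)cc(OCc2ccccc2)c1C=O | intermediate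
17 | 2-(benzyloxy)-4-methoxy-6-pentylbenzoic acid | CCCCCc1cc(OC)cc(OCc2ccccc2)c1C(=O)O | intermediate
18 | 2-(benzyloxy)-4-methoxy-6-pentylbenzoyl chloride | CCCCCc1cc(OC)cc(OCc2ccccc2)c1C(=O)Cl | intermediate (not isolated)
19 | benzyl 4-{[2-(benzyloxy)-4-methoxy-6-pentylbenzoyl]oxy}-2-heptyl-6-hydroxybenzoate | CCCCCCCc1cc(OC(=O)c2c(OCc3ccccc3)cc(OC)cc2CCCCC)cc(O)c1C(=O)OCc1ccccc1 | intermediate
20 | benzyl 4-{[2-(benzyloxy)-4-methoxy-6-pentylbenzoyl]oxy}-2-heptyl-6-methoxybenzoate | CCCCCCCc1cc(OC(=O)c2c(OCc3ccccc3)cc(OC)cc2CCCCC)cc(OC)c1C(=O)OCc1ccccc1 | intermediate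
21 | 2-heptyl-4-[(2-hydroxy-4-methoxy-6-pentylbenzoyl)oxy]-6-methoxybenzoic acid | CCCCCCCc1cc(OC(=O)c2c(O)cc(OC)cc2CCCCC)cc(OC)c1C(=O)O | target

Total step count: 11. Longest linear sequence: 7 steps (steps 1, 2, 3, 4, 9, 10, 11 from dioxinone 1; the olivetol branch, steps 5 to 8 followed by 9 to 11, is equally long).

Steps most likely to fail

1. Step 4. The open chain may fold the wrong way (O-cyclisation onto the ester or Claisen-type C-acylation), exchange its ester with the solvent, or stall before dehydration. The fallback closes the ring while the ester is still masked. It sets out from diketo-dioxinone 6, which is treated with Et3N in CH2Cl2 at room temperature. The dienolate formed at the ring-bound CH2 should attack the C7 ketone through the dioxinone carbon that corresponds to chain C2, and dehydration should give 5-heptyl-7-hydroxy-2,2-dimethyl-4H-1,3-benzodioxin-4-one F1. In this compound neither pyranone formation nor ester exchange is possible. Opening of the benzodioxinone with sodium benzyl oxide (BnOH, NaH, THF, 0 °C → rt) releases acetone and comes back to the route at resorcylate 11.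

2. Step 2. The acylation may be cut short by proton transfer from the more acidic product to the dianion, or diverted into O-acylation and double acylation by the reactive acid chloride. The fallback replaces the Claisen acylation by an aldol addition followed by oxidation. It sets out from keto-dioxinone 3, whose dianion 5 (LiN(iPr)2, THF, −78 °C) is added to octanal; the alkoxide formed cannot quench the dianion. This should give racemic 6-(4-hydroxy-2-oxoundecyl)-2,2-dimethyl-4H-1,3-dioxin-4-one F2. Oxidation of the secondary alcohol with Dess–Martin periodinane (CH2Cl2, rt) comes back to the route at diketo-dioxinone 6.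

3. Step 10. Base-mediated methylation of the hydrogen-bonded phenol may be slow enough for acyl transfer or cleavage of the depside link by phenoxide or carbonate to compete. The fallback installs the methyl ether before the depside bond exists. It sets out from resorcylate 11 and proceeds as follows:
- The free B-C4 hydroxyl is allylated selectively (allyl bromide, K2CO3, acetone, rt) to give benzyl 2-heptyl-6-hydroxy-4-(prop-2-en-1-yloxy)benzoate F3.
- The chelated hydroxyl is methylated (MeI, K2CO3, DMF, 50 °C) to give benzyl 2-heptyl-6-methoxy-4-(prop-2-en-1-yloxy)benzoate F4.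
- The allyl ether is removed with Pd(PPh3)4 and morpholine (THF, rt) to give benzyl 2-heptyl-4-hydroxy-6-methoxybenzoate F5.
- Acylation of F5 with acid chloride 18 (pyridine, 4-(dimethylamino)pyridine, CH2Cl2) comes back to the route at compound 20, which is carried into step 11 unchanged.

Further compounds
F1 | step 4 | 5-heptyl-7-hydroxy-2,2-dimethyl-4H-1,3-benzodioxin-4-one | CCCCCCCc1cc(O)cc2OC(C)(C)OC(=O)c12
F2 | step 2 | 6-(4-hydroxy-2-oxoundecyl)-2,2-dimethyl-4H-1,3-dioxin-4-one (racemic) | CCCCCCCC(O)CC(=O)CC1=CC(=O)OC(C)(C)O1
F3 | step 10 | benzyl 2-heptyl-6-hydroxy-4-(prop-2-en-1-yloxy)benzoate | CCCCCCCc1cc(OCC=C)cc(O)c1C(=O)OCc1ccccc1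
F4 | step 10 | benzyl 2-heptyl-6-methoxy-4-(prop-2-en-1-yloxy)benzoate | CCCCCCCc1cc(OCC=C)cc(OC)c1C(=O)OCc1ccccc1
F5 | step 10 | benzyl 2-heptyl-4-hydroxy-6-methoxybenzoate | CCCCCCCc1cc(O)cc(OC)c1C(=O)OCc1ccccc1
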